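**Strategy.** The target is cut at C13–C14, the bond between the ethylene tether and the tertiary carbinol carbon of ring C. In the key step the primary alkylcerium of the ring A/B half (made from an iodo alcohol) adds to the C14 ketone of the ring C/D half. This ketone is a 2,2,6-trisubstituted cyclohexanone locked by the trans-fused oxepane ring D, flanked by quaternary C19 (axial methyl) and C15 (equatorial methyl), so one equatorial addition forges C13–C14 and sets the C14 carbinol. Both partners come from one diepoxy iodide by silyl-triflate oxa-/carbacyclisation cascades that build each trans-fused oxepane–cyclohexane pair in a single operation.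

Key step: step 14

Remark: atoms carry the sodwanone numbering (ring A = C2–C7 oxepane with the C3 acetate, ring B = C6–C11 cyclohexane, C12–C13 tether, ring C = C14–C19 cyclohexane, ring D = C18–C23 oxepane with the C22 ketone); compounds 1, 5, 13 and 16 and the D-fructose-derived ketone catalyst are taken as commercial.

**Common diepoxy iodide**

Step 1
Reactants: 1 geraniol
Product: 2 (2S,3S)-2,3-epoxygeraniol
Conditions: Ti(OiPr)4 (5 mol%), L-(+)-diethyl tartrate (7 mol%), t-BuOOH, 4 Å MS, CH2Cl2, −20 °C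
Reagents that add atoms: tert-butyl hydroperoxide, CC(C)(C)OO
Why: Sharpless asymmetric epoxidation of the allylic alcohol, in which the L-(+)-tartrate/titanium complex delivers oxygen to one face of the 2,3-alkene only and so sets the two epoxide carbons that become the ring-fusion centres C7/C6 and C18/C19, while the isolated 6,7-alkene does not react.

Step 2
Reactants: 2 (2S,3S)-2,3-epoxygeraniol
Product: 3 (2S,3S,6R)-2,3:6,7-diepoxy-3,7-dimethyloctan-1-ol
Conditions: 1,2:4,5-di-O-isopropylidene-β-D-erythro-2,3-hexodiulo-2,6-pyranose (30 mol%), KHSO5 (Oxone), K2CO3, Bu4NHSO4, aq. Na2B4O7/Na2EDTA (pH 10.5), MeCN–CH2(OMe)2, 0 °C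
Reagents that add atoms: potassium peroxymonosulfate, [K+].[O-]S(=O)(=O)OO
Why: Shi epoxidation, in which the dioxirane of the D-fructose-derived ketone attacks the remaining trisubstituted alkene through a spiro transition state and should give the (6R)-epoxide under reagent control (this carbon becomes C3 and C22).

Step 3
Reactants: 3 (2S,3S,6R)-2,3:6,7-diepoxy-3,7-dimethyloctan-1-ol
Product: 4 (2R,3S,6R)-2,3:6,7-diepoxy-1-iodo-3,7-dimethyloctane
Conditions: PPh3, I2, imidazole, CH2Cl2, 0 °C
Reagents that add atoms: iodine, II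
Why: Appel-type iodination of the primary alcohol through the alkoxyphosphonium ion; the buffered, cold conditions spare both trisubstituted epoxides and no stereocentre is touched (the C2 descriptor changes only because iodine alters the priorities).

**Ring C/D ketone**

Step 4
Reactants: 5 trimethyl(2-methylallyl)silane; 4 (2R,3S,6R)-2,3:6,7-diepoxy-1-iodo-3,7-dimethyloctane
Product: 7 trimethyl[(1E,5S,6S,9R)-5,6:9,10-diepoxy-2,6,10-trimethylundec-1-en-1-yl]silane, via lithiated allylsilane 6 (not isolated)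
Conditions: 5, s-BuLi, TMEDA, THF, −78 °C; then 4, −78 → −20 °C
Reagents that add atoms: none
Why: Metalation of the allylsilane at the silicon-bearing CH2 gives a silyl-stabilised allyl anion that should be alkylated by the primary iodide at its γ-terminus, remote from silicon (SN2 alkylation of a 1-silylallyl anion), to give the E-vinylsilane; the hindered epoxides are not attacked at low temperature.

Step 5
Reactants: 7 trimethyl[(1E,5S,6S,9R)-5,6:9,10-diepoxy-2,6,10-trimethylundec-1-en-1-yl]silane
Product: 8 triethyl{[(3R,5aS,9aS)-2,2,5a,7-tetramethyl-2,3,4,5,5a,8,9,9a-octahydro-1-benzoxepin-3-yl]oxy}silane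
Conditions: Et3SiOTf, 2,6-di-tert-butyl-4-methylpyridine, CH2Cl2, −78 °C
Reagents that add atoms: triethylsilyl trifluoromethanesulfonate, CC[Si](CC)(CC)OS(=O)(=O)C(F)(F)F
Why: Tandem oxa-/carbacyclisation (epoxide-opening cascade terminated by a vinylsilane): the silylated terminal epoxide is opened at its tertiary carbon by the neighbouring epoxide oxygen, and the resulting bicyclic epoxonium ion is opened at tertiary C19 by ipso attack of the vinylsilane with inversion through a chair (trans ring fusion, C18 and C22 retained); the β-silyl cation then loses Me3Si to place the alkene at C14=C15, and the promoter ends as the C22 silyl ether.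

Step 6
Reactants: 8 triethyl{[(3R,5aS,9aS)-2,2,5a,7-tetramethyl-2,3,4,5,5a,8,9,9a-octahydro-1-benzoxepin-3-yl]oxy}silane
Product: 10 (3R,5aS,6S,7R,9aS)-2,2,5a,7-tetramethyl-3-[(triethylsilyl)oxy]decahydro-1-benzoxepin-6-ol, via alkylborane 9 (not isolated)
Conditions: BH3·THF, THF, 0 °C → rt; then NaOH, H2O2, 0 °C
Reagents that add atoms: hydrogen peroxide, OO
Why: Hydroboration–oxidation, in which boron adds to the less substituted C14, expected from the face anti to the axial C19 methyl, and is oxidised with retention; the two new centres do not matter because C14 is oxidised and C15 equilibrated in step 7.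

Step 7
Reactants: 10 (3R,5aS,6S,7R,9aS)-2,2,5a,7-tetramethyl-3-[(triethylsilyl)oxy]decahydro-1-benzoxepin-6-ol
Product: 12 (3R,5aR,7S,9aS)-2,2,5a,7-tetramethyl-3-[(triethylsilyl)oxy]octahydro-1-benzoxepin-6(2H)-one, via C15-epimeric ketone 11 (not isolated)
Conditions: Dess–Martin periodinane, NaHCO3, CH2Cl2, rt; then DBU (cat.), CH2Cl2, rt
Reagents that add atoms: none
Why: Dess–Martin oxidation followed by base-mediated epimerisation under thermodynamic control, which moves the C15 methyl to the equatorial position and removes its 1,3-diaxial clash with the axial C19 methyl.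

**Ring A/B iodo alcohol**

Step 8
Reactants: 13 dimethyl (2-oxopropyl)phosphonate; 4 (2R,3S,6R)-2,3:6,7-diepoxy-1-iodo-3,7-dimethyloctane
Product: 15 dimethyl [(5S,6S,9R)-5,6:9,10-diepoxy-6,10-dimethyl-2-oxoundecyl]phosphonate, via phosphonate dianion 14 (not isolated)
Conditions: 13, NaH, THF, 0 °C; n-BuLi, 0 °C; then 4, 0 °C → rt
Reagents that add atoms: none
Why: γ-Alkylation of a β-ketophosphonate dianion, whose more reactive terminal carbanion displaces the primary iodide (SN2) while the stabilised α-position stays untouched; no stereocentre is involved.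

Step 9
Reactants: 15 dimethyl [(5S,6S,9R)-5,6:9,10-diepoxy-6,10-dimethyl-2-oxoundecyl]phosphonate; 16 (tert-butyldimethylsilyloxy)acetaldehyde
Product: 17 (2E,7S,8S,11R)-1-[(tert-butyldimethylsilyl)oxy]-7,8:11,12-diepoxy-8,12-dimethyltridec-2-en-4-one
Conditions: Ba(OH)2·8H2O, THF–H2O (40:1), rt
Reagents that add atoms: none
Why: Horner–Wadsworth–Emmons olefination under mild hydroxide conditions, which should give the E-enone without harming the epoxides or the silyl ether.

Step 10
Reactants: 17 (2E,7S,8S,11R)-1-[(tert-butyldimethylsilyl)oxy]-7,8:11,12-diepoxy-8,12-dimethyltridec-2-en-4-one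
Product: 18 (3Z,7S,8S,11R)-1-[(tert-butyldimethylsilyl)oxy]-7,8:11,12-diepoxy-8,12-dimethyl-4-[(triethylsilyl)oxy]tridec-3-ene
Conditions: Et3SiH, RhCl(PPh3)3 (2 mol%), benzene, 50 °C
Reagents that add atoms: triethylsilane, CC[SiH](CC)CC
Why: Rhodium-catalysed 1,4-hydrosilylation of the enone, which gives the silyl enol ether regiospecifically at C10=C11 and so fixes C11 as the nucleophilic carbon; the neutral conditions spare the epoxides.

Step 11
Reactants: 18 (3Z,7S,8S,11R)-1-[(tert-butyldimethylsilyl)oxy]-7,8:11,12-diepoxy-8,12-dimethyl-4-[(triethylsilyl)oxy]tridec-3-ene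
Product: 20 (3R,5aS,6S,9aS)-6-{2-[(tert-butyldimethylsilyl)oxy]ethyl}-3-hydroxy-2,2,5a-trimethyloctahydro-1-benzoxepin-7(2H)-one, via trimethylsilyl ether ketone 19 (not isolated)
Conditions: Me3SiOTf, 2,6-di-tert-butyl-4-methylpyridine, CH2Cl2, −78 °C; then K2CO3, MeOH, rt
Reagents that add atoms: none
Why: Tandem oxa-/carbacyclisation terminated by a silyl enol ether: the activated terminal epoxide is opened by the internal epoxide oxygen and C11 attacks tertiary C6 with inversion through a chair (trans-fused rings A/B, C7 and C3 retained); K2CO3/MeOH then cleaves the Me3Si ether and equilibrates the epimerisable C11 to the equatorial side chain.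

Step 12
Reactants: 20 (3R,5aS,6S,9aS)-6-{2-[(tert-butyldimethylsilyl)oxy]ethyl}-3-hydroxy-2,2,5a-trimethyloctahydro-1-benzoxepin-7(2H)-one
Product: 22 (3R,5aS,6R,9aS)-6-(2-hydroxyethyl)-2,2,5a-trimethyl-7-methylidenedecahydro-1-benzoxepin-3-ol, via silyl ether alkene 21 (not isolated)
Conditions: Ph3PCH3Br, KOtBu (excess), THF, 0 → 50 °C; then Bu4NF, THF, rt
Reagents that add atoms: methyltriphenylphosphonium bromide, C[P+](c1ccccc1)(c1ccccc1)c1ccccc1.[Br-]
Why: Wittig methylenation of the ring B ketone (the free C3 hydroxyl only consumes ylide and the basic medium keeps C11 in its stable equatorial configuration), followed by fluoride cleavage of the primary silyl ether.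

Step 13
Reactants: 22 (3R,5aS,6R,9aS)-6-(2-hydroxyethyl)-2,2,5a-trimethyl-7-methylidenedecahydro-1-benzoxepin-3-ol
Product: 23 (3R,5aS,6R,9aS)-6-(2-iodoethyl)-2,2,5a-trimethyl-7-methylidenedecahydro-1-benzoxepin-3-ol
Conditions: PPh3, I2, imidazole, CH2Cl2, 0 °C
Reagents that add atoms: iodine, II
Why: Appel-type iodination that is selective for the primary alcohol, because the secondary C3 hydroxyl next to the fully substituted C2 is too hindered to form or displace the phosphonium intermediate.

**Fragment union and end game**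

Step 14
Reactants: 23 (3R,5aS,6R,9aS)-6-(2-iodoethyl)-2,2,5a-trimethyl-7-methylidenedecahydro-1-benzoxepin-3-ol; 12 (3R,5aR,7S,9aS)-2,2,5a,7-tetramethyl-3-[(triethylsilyl)oxy]octahydro-1-benzoxepin-6(2H)-one
Product: 26 C13–C14 coupled 3,14-diol 22-triethylsilyl ether, via lithium alkoxide alkyllithium 24 (not isolated), via alkylcerium dichloride 25 (not isolated)
Conditions: 23, t-BuLi (3.1 equiv), Et2O, −78 °C; CeCl3, THF, −78 °C; then 12, THF, −78 → −20 °C; aq. NH4Cl
Reagents that add atoms: none
Why: Iodine–lithium exchange on 23 (the first equivalent of t-BuLi only deprotonates the C3 hydroxyl) and transmetalation give the weakly basic, strongly oxophilic alkylcerium 25, which adds to the cerium-activated C14 carbonyl of 12; the closest known reaction type is the organocerium 1,2-addition to hindered, enolisable ketones. No ring is closed. The new C14 stereocentre is controlled by the substrate: the cyclohexanone is locked in one chair by the trans-fused oxepane, and its carbonyl is flanked by two equatorial α-substituents (the C15 methyl and the C19–C20 ring bond) that resist movement of the metal-bound oxygen into the equatorial position, so the reagent should enter along the equatorial trajectory, anti to the C15 methyl, leaving the oxygen axial and trans to the angular C19 methyl. This is the sense generally found for 2,2,6-trisubstituted cyclohexanones with an equatorial 6-methyl group, and it places the large chain in the thermodynamically preferred equatorial position. The step needs addition to win over enolisation at the epimerisable C15, which the cerium reagent secures; the exocyclic alkene and the silyl ether are inert and the C3 lithium alkoxide is a spectator.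

Step 15
Reactants: 26 C13–C14 coupled 3,14-diol 22-triethylsilyl ether
Product: 27 3-acetate 14-ol 22-triethylsilyl ether
Conditions: Ac2O, DMAP (cat.), pyridine, CH2Cl2, rt
Reagents that add atoms: acetic anhydride, CC(=O)OC(C)=O
Why: DMAP-catalysed acetylation of the secondary C3 hydroxyl; the tertiary C14 hydroxyl, buried between C19 and C15, should not be acylated under these conditions.

Step 16
Reactants: 27 3-acetate 14-ol 22-triethylsilyl ether
Product: 28 3-acetate 14,22-diol
Conditions: HF·pyridine, pyridine, THF, 0 °C → rt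
Reagents that add atoms: none
Why: Fluoride-mediated cleavage of the triethylsilyl ether under buffered conditions that leave the acetate, the tertiary alcohol and the exocyclic alkene intact.

Step 17
Reactants: 28 3-acetate 14,22-diol
Product: 29 target
Conditions: Dess–Martin periodinane, NaHCO3, CH2Cl2, rt
Reagents that add atoms: none
Why: Dess–Martin oxidation of the only oxidisable alcohol, the secondary C22 hydroxyl, to the oxepanone; the tertiary C14 alcohol, the acetate and the alkene do not react.

**Compound list**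

1 | geraniol, (2E)-3,7-dimethylocta-2,6-dien-1-ol | CC(C)=CCC/C(C)=C/CO | starting material
2 | (2S,3S)-2,3-epoxygeraniol (trans epoxide) | OC[C@@H]1O[C@@]1(C)CCC=C(C)C | intermediate
3 | (2S,3S,6R)-2,3:6,7-diepoxy-3,7-dimethyloctan-1-ol | OC[C@@H]1O[C@@]1(C)CC[C@H]1OC1(C)C | intermediate
4 | (2R,3S,6R)-2,3:6,7-diepoxy-1-iodo-3,7-dimethyloctane (same spatial arrangement as 3) | IC[C@@H]1O[C@@]1(C)CC[C@H]1OC1(C)C | intermediate
5 | trimethyl(2-methylallyl)silane | C=C(C)C[Si](C)(C)C | starting material
6 | [2-methyl-1-(trimethylsilyl)allyl]lithium | C=C(C)C([Li])[Si](C)(C)C | intermediate (not isolated)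
7 | trimethyl[(1E,5S,6S,9R)-5,6:9,10-diepoxy-2,6,10-trimethylundec-1-en-1-yl]silane | C[Si](C)(C)/C=C(C)/CC[C@@H]1O[C@@]1(C)CC[C@H]1OC1(C)C | intermediate
8 | triethyl{[(3R,5aS,9aS)-2,2,5a,7-tetramethyl-2,3,4,5,5a,8,9,9a-octahydro-1-benzoxepin-3-yl]oxy}silane (trans-fused, C14=C15 alkene) | C1=C(C)CC[C@@H]2OC(C)(C)[C@H](O[Si](CC)(CC)CC)CC[C@]21C | intermediate
9 | C14 alkylborane (R–BH2) from 8, boron and new C15–H on the face anti to the C19 methyl | B[C@H]1[C@H](C)CC[C@@H]2OC(C)(C)[C@H](O[Si](CC)(CC)CC)CC[C@]21C | intermediate (not isolated)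
10 | (3R,5aS,6S,7R,9aS)-2,2,5a,7-tetramethyl-3-[(triethylsilyl)oxy]decahydro-1-benzoxepin-6-ol (expected major diastereomer) | O[C@H]1[C@H](C)CC[C@@H]2OC(C)(C)[C@H](O[Si](CC)(CC)CC)CC[C@]21C | intermediate
11 | (3R,5aR,7R,9aS)-2,2,5a,7-tetramethyl-3-[(triethylsilyl)oxy]octahydro-1-benzoxepin-6(2H)-one (axial C15 methyl) | O=C1[C@H](C)CC[C@@H]2OC(C)(C)[C@H](O[Si](CC)(CC)CC)CC[C@]21C | intermediate (not isolated)
12 | (3R,5aR,7S,9aS)-2,2,5a,7-tetramethyl-3-[(triethylsilyl)oxy]octahydro-1-benzoxepin-6(2H)-one (equatorial C15 methyl) | O=C1[C@@H](C)CC[C@@H]2OC(C)(C)[C@H](O[Si](CC)(CC)CC)CC[C@]21C | intermediate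
13 | dimethyl (2-oxopropyl)phosphonate | COP(=O)(OC)CC(C)=O | starting material
14 | sodium lithium dianion of 13 | COP(=O)(OC)[CH-]C(=O)[CH2-].[Na+].[Li+] | intermediate (not isolated)
15 | dimethyl [(5S,6S,9R)-5,6:9,10-diepoxy-6,10-dimethyl-2-oxoundecyl]phosphonate | COP(=O)(OC)CC(=O)CC[C@@H]1O[C@@]1(C)CC[C@H]1OC1(C)C | intermediate
16 | (tert-butyldimethylsilyloxy)acetaldehyde | CC(C)(C)[Si](C)(C)OCC=O | starting material
17 | (2E,7S,8S,11R)-1-[(tert-butyldimethylsilyl)oxy]-7,8:11,12-diepoxy-8,12-dimethyltridec-2-en-4-one | CC(C)(C)[Si](C)(C)OC/C=C/C(=O)CC[C@@H]1O[C@@]1(C)CC[C@H]1OC1(C)C | intermediate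
18 | (3Z,7S,8S,11R)-1-[(tert-butyldimethylsilyl)oxy]-7,8:11,12-diepoxy-8,12-dimethyl-4-[(triethylsilyl)oxy]tridec-3-ene | CC(C)(C)[Si](C)(C)OCC/C=C(\O[Si](CC)(CC)CC)CC[C@@H]1O[C@@]1(C)CC[C@H]1OC1(C)C | intermediate
19 | trans-fused ring A/B ketone with C3 trimethylsilyl ether (C11 epimers) | O=C1CC[C@@H]2OC(C)(C)[C@H](O[Si](C)(C)C)CC[C@@]2(C)C1CCO[Si](C)(C)C(C)(C)C | intermediate (not isolated)
20 | (3R,5aS,6S,9aS)-6-{2-[(tert-butyldimethylsilyl)oxy]ethyl}-3-hydroxy-2,2,5a-trimethyloctahydro-1-benzoxepin-7(2H)-one | O=C1CC[C@@H]2OC(C)(C)[C@H](O)CC[C@@]2(C)[C@@H]1CCO[Si](C)(C)C(C)(C)C | intermediate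
21 | (3R,5aS,6R,9aS)-6-{2-[(tert-butyldimethylsilyl)oxy]ethyl}-2,2,5a-trimethyl-7-methylidenedecahydro-1-benzoxepin-3-ol | C=C1CC[C@@H]2OC(C)(C)[C@H](O)CC[C@@]2(C)[C@@H]1CCO[Si](C)(C)C(C)(C)C | intermediate (not isolated)
22 | (3R,5aS,6R,9aS)-6-(2-hydroxyethyl)-2,2,5a-trimethyl-7-methylidenedecahydro-1-benzoxepin-3-ol | C=C1CC[C@@H]2OC(C)(C)[C@H](O)CC[C@@]2(C)[C@@H]1CCO | intermediate
23 | (3R,5aS,6R,9aS)-6-(2-iodoethyl)-2,2,5a-trimethyl-7-methylidenedecahydro-1-benzoxepin-3-ol | C=C1CC[C@@H]2OC(C)(C)[C@H](O)CC[C@@]2(C)[C@@H]1CCI | intermediate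
24 | C13 alkyllithium of 23 carrying the C3 lithium alkoxide | C=C1CC[C@@H]2OC(C)(C)[C@H](O[Li])CC[C@@]2(C)[C@@H]1CC[Li] | intermediate (not isolated)
25 | C13 alkylcerium dichloride carrying the C3 lithium alkoxide | C=C1CC[C@@H]2OC(C)(C)[C@H](O[Li])CC[C@@]2(C)[C@@H]1CC[Ce](Cl)Cl | intermediate (not isolated)
26 | coupled product: target skeleton with free C3–OH, tertiary C14–OH (axial, trans to the C19 methyl) and C22–OSiEt3 | C=C1CC[C@@H]2OC(C)(C)[C@H](O)CC[C@@]2(C)[C@@H]1CC[C@]1(O)[C@@H](C)CC[C@@H]2OC(C)(C)[C@H](O[Si](CC)(CC)CC)CC[C@]21C | intermediate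
27 | as 26 with the C3 hydroxyl acetylated | C=C1CC[C@@H]2OC(C)(C)[C@H](OC(C)=O)CC[C@@]2(C)[C@@H]1CC[C@]1(O)[C@@H](C)CC[C@@H]2OC(C)(C)[C@H](O[Si](CC)(CC)CC)CC[C@]21C | intermediate
28 | as 27 with free C22–OH | C=C1CC[C@@H]2OC(C)(C)[C@H](OC(C)=O)CC[C@@]2(C)[C@@H]1CC[C@]1(O)[C@@H](C)CC[C@@H]2OC(C)(C)[C@H](O)CC[C@]21C | intermediate
29 | target | C=C1CC[C@@H]2OC(C)(C)[C@H](OC(C)=O)CC[C@@]2(C)[C@@H]1CC[C@]1(O)[C@@H](C)CC[C@@H]2OC(C)(C)C(=O)CC[C@]21C | target

**Step count.** Total: 17 steps. Longest linear sequence: 13 steps (1–3, 8–13, 14–17).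

**Steps most likely to fail**

Step 14 (key step). What may go wrong is poor facial selectivity (axial instead of equatorial entry of the carbon nucleophile, giving the C14 epimer), or enolisation of the hindered ketone instead of addition. The fallback keeps the same C13–C14 union but brings the oxygen in last; it sets out from 23 and 12 and returns at 26. Compound 23 is alkylated with Ph2P(O)H/KN(SiMe3)2 (Michaelis–Becker) to the phosphine oxide F1. Its dianion (n-BuLi, THF, −78 °C) adds to 12 to give the β-hydroxy phosphine oxide F2, whose configuration at C13 and C14 is irrelevant. Horner–Wittig elimination (NaH, DMF, 50 °C) gives the C13=C14 exocyclic alkene F3. One equivalent of mCPBA at −20 °C should epoxidise this trisubstituted alkene before the 1,1-disubstituted one, from the face anti to the axial C19 methyl, giving the spiro-epoxide F4 with the oxygen axial on C14. LiEt3BH then delivers hydride to the secondary C13 and gives 26.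

Step 5. What may go wrong is premature termination of the cascade: the sterically loaded, only moderately nucleophilic vinylsilane may fail to capture the tertiary cation, so that oxacyclisation is followed by elimination or triflate capture. The fallback uses a silyl enol ether terminator and a later carbonyl transposition; it sets out from 15 and returns at 12. Compound 15 is O-silylated (NaH, t-BuMe2SiCl, THF) to the silyl enol ether F5. The Et3SiOTf cascade then gives the bicyclic β-ketophosphonate F6 (C15 ketone, C14 phosphonate, C22–OSiEt3). Horner–Wadsworth–Emmons reaction with aqueous formaldehyde/K2CO3 gives the α-methylene ketone F7, and MeLi/CeCl3 adds 1,2 to give the tertiary allylic alcohol F8. Ozonolysis (O3, then Me2S) gives the α-hydroxy ketone F9 with the carbonyl now at C14. SmI2 (THF/MeOH) removes the C15 hydroxyl, and DBU equilibration gives 12.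

Step 4. What may go wrong is ambident reactivity of the silylallyl anion (α- instead of γ-alkylation), metalation at the methyl group instead of the CH2Si group, or iodine–lithium exchange on 4. The fallback replaces the anion alkylation by an sp3–sp2 cross-coupling; it sets out from 3 and returns at 7. Compound 3 is oxidised (Dess–Martin periodinane, NaHCO3) to the epoxy aldehyde F10, which Wittig methylenation (Ph3P=CH2) converts to the vinyl epoxide F11. Hydroboration with 9-BBN gives the B-alkyl borane F12, and Suzuki–Miyaura coupling with (E)-(2-bromoprop-1-en-1-yl)trimethylsilane (Pd(dppf)Cl2, Cs2CO3, DMF/H2O) gives 7 as the pure E isomer.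

**Further compounds**

F1 | step 14 | (3R,5aS,6R,9aS)-6-[2-(diphenylphosphoryl)ethyl]-2,2,5a-trimethyl-7-methylidenedecahydro-1-benzoxepin-3-ol | C=C1CC[C@@H]2OC(C)(C)[C@H](O)CC[C@@]2(C)[C@@H]1CCP(=O)(c1ccccc1)c1ccccc1
F2 | step 14 | β-hydroxy phosphine oxide from F1 and 12 (C13 and C14 as a mixture) | C=C1CC[C@@H]2OC(C)(C)[C@H](O)CC[C@@]2(C)[C@@H]1CC(P(=O)(c1ccccc1)c1ccccc1)C1(O)[C@@H](C)CC[C@@H]2OC(C)(C)[C@H](O[Si](CC)(CC)CC)CC[C@]21C
F3 | step 14 | C13=C14 exocyclic alkene (E/Z mixture) | C=C1CC[C@@H]2OC(C)(C)[C@H](O)CC[C@@]2(C)[C@@H]1CC=C1[C@@H](C)CC[C@@H]2OC(C)(C)[C@H](O[Si](CC)(CC)CC)CC[C@]21C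
F4 | step 14 | C13–C14 spiro-epoxide with oxygen axial on C14 (C13 as a mixture) | C=C1CC[C@@H]2OC(C)(C)[C@H](O)CC[C@@]2(C)[C@@H]1CC2O[C@]23[C@@H](C)CC[C@@H]4OC(C)(C)[C@H](O[Si](CC)(CC)CC)CC[C@]43C
F5 | step 5 | tert-butyldimethylsilyl enol ether of 15 | COP(=O)(OC)C=C(O[Si](C)(C)C(C)(C)C)CC[C@@H]1O[C@@]1(C)CC[C@H]1OC1(C)C
F6 | step 5 | trans-fused bicyclic β-ketophosphonate (C15 ketone, C14 phosphonate, C22 triethylsilyl ether) | O=C1CC[C@@H]2OC(C)(C)[C@H](O[Si](CC)(CC)CC)CC[C@@]2(C)C1P(=O)(OC)OC
F7 | step 5 | bicyclic α-methylene ketone (C14 methylidene, C15 ketone) | O=C1CC[C@@H]2OC(C)(C)[C@H](O[Si](CC)(CC)CC)CC[C@@]2(C)C1=C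
F8 | step 5 | tertiary allylic alcohol (C15 methyl carbinol, C14 methylidene) | CC1(O)CC[C@@H]2OC(C)(C)[C@H](O[Si](CC)(CC)CC)CC[C@@]2(C)C1=C
F9 | step 5 | α-hydroxy ketone (C14 ketone, C15 methyl carbinol) | CC1(O)CC[C@@H]2OC(C)(C)[C@H](O[Si](CC)(CC)CC)CC[C@@]2(C)C1=O
F10 | step 4 | (2R,3S,6R)-2,3:6,7-diepoxy-3,7-dimethyloctanal | O=C[C@@H]1O[C@@]1(C)CC[C@H]1OC1(C)C
F11 | step 4 | (3S,4S,7R)-3,4:7,8-diepoxy-4,8-dimethylnon-1-ene | C=C[C@@H]1O[C@@]1(C)CC[C@H]1OC1(C)C
F12 | step 4 | B-alkyl-9-borabicyclo[3.3.1]nonane from F11 | C(C[C@@H]1O[C@@]1(C)CC[C@H]1OC1(C)C)B1C2CCCC1CCC2
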